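Take a small charge of catalyst, 6.00 mM of Q on 300 mM of L in the winter run, and ask what twice that charge buys you, which is what the autumn run tried.

| flask | L | Q | G | time |
|---|---|---|---|---|
| winter | 300 mM | 6.00 mM |  |  |
| dawn | 150 mM | 6.00 mM |  |  |
| dusk | 300 mM | 6.00 mM | 150 mM |  |
| autumn | 300 mM | 12.0 mM |  |  |
| summer | 60.0 mM | 6.00 mM |  | 5.0 min |

| run | time / min | [L] / mM |
|---|---|---|
| winter run | 0.62 | 292.7 |
| winter run | 1.2 | 283.6 |
| winter run | 1.9 | 269.4 |
| winter run | 2.5 | 254.1 |
| winter run | 3.1 | 239.9 |
| winter run | 3.8 | 219.7 |
| winter run | 4.4 | 197.2 |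
| winter run | 5.0 | 175.7 |
| dawn run | 0.62 | 146.2 |
| dawn run | 1.2 | 141.1 |
| dawn run | 1.9 | 134.5 |
| dawn run | 2.5 | 128.3 |
| dawn run | 3.1 | 121.2 |
| dawn run | 3.8 | 114.7 |
| dawn run | 4.4 | 110.3 |
| dawn run | 5.0 | 100.6 |
| dusk run | 0.62 | 255.7 |
| dusk run | 1.2 | 210.5 |
| dusk run | 1.9 | 160.4 |
| dusk run | 2.5 | 122.9 |
| dusk run | 3.1 | 91.4 |
| dusk run | 3.8 | 62.3 |
| dusk run | 4.4 | 42.9 |
| dusk run | 5.0 | 30.5 |
| autumn run | 0.62 | 282.4 |
| autumn run | 1.2 | 262.5 |
| autumn run | 1.9 | 235.7 |
| autumn run | 2.5 | 207.7 |
| autumn run | 3.1 | 182.3 |
| autumn run | 3.8 | 149.8 |
| autumn run | 4.4 | 123.0 |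
| autumn run | 5.0 | 98.9 |

(readings scatter by 0.9 mM)

- Overall: L -> G, with Q as catalyst.
- Constant volume, constant temperature.
- Bound and free are read together.
- An order is taken over about fifteen percent of the charge, up and down.

* order of the initial rate in [Q], near the charge of the winter run, the rate being that where two percent of its L are G
* order of the initial rate in [L], near the charge of the winter run, the rate being that where two percent of its L are G (one fixed amount of G, the same in the runs compared)
* the dawn run starts with 150 mM less of L than the winter run, and with no G. Compared where both hold the same amount of L, once fifteen percent of what the dawn run was charged with has turned into G, is the dawn run faster, slower or alike (within a tenth)?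
* L in the summer run at 5.0 min, as a share of the L charged

The zero of your scale is a catalyst whose whole charge works: on its own, such a catalyst gives twice the rate from twice the Q, an order of one in c_Q, and the flask is read by how far it strays from that. The first way to the order is direct. The autumn run reaches 282.4 mM of L at 0.62 min and the winter run reaches 283.6 mM at 1.2 min, so these two windows span nearly the same c_L and c_G, and their mean rates, 28.4 mM min⁻¹ against 13.7 mM min⁻¹, stand at a ratio of 2.08, which is an order of 1.05 across that doubling.

The second way goes through shares. The dusk run, charged with 150 mM of G, loses L at 74.6 mM min⁻¹ over its first 1.2 min, far faster than the winter run, so G opens a second route, autocatalysis. If that extra rate goes as c_L times c_G, its constant reads 1.29 M⁻¹ min⁻¹. In the early winter window the G route then carries 3.08 mM min⁻¹, leaving 10.6 mM min⁻¹ to the catalyst route, a share of 0.775. If the catalyst route is proportional to c_Q, that share is the order.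

The two ways part, and the direct one assumes nothing about the catalyst, so the share is the one that cheats. Take the same G route from the autumn window and the catalyst route grows by a factor of 2.39, more than the charge grew. A straight line in c_Q that gives this ratio cuts the axis at 1.69 mM, and this reading is the dead charge, the Q put in that does no work. Your rule for the local order is then the catalyst share times c_Q over c_Q less the dead charge, which gives 1.08 for the winter charge, a reckoning that carries the scatter of a few early readings.

The forecast differs from this reckoning, with 0.85 in c_Q on the ground that “The Q route is 84% of the rate”, and it also gives 0.66 in c_L, the dawn run slower, and 70% for the summer run. The flask gives 1.0 in c_Q and 0.69 in c_L, the dawn run slower, and 71.1% for the summer run.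

    Q + L ⇌ QL (115.8 M⁻¹ min⁻¹, 46.02 min⁻¹)
    QL → G + Q (6.060 min⁻¹)
    Q + Zu → Ze
    L + G → 2 G (1.314 M⁻¹ min⁻¹)

The step of Q with Zu to Ze lifts the order in c_Q to 1.0, as the simulated winter run without that step proves. Carry the dead charge of 1.69 mM to that second flask: with the whole 6.00 mM of Q working, the catalyst route rises from 10.6 mM min⁻¹ to 14.7 mM min⁻¹ beside the same G route of 3.08 mM min⁻¹, so its share, and with it the order, comes to 0.827. The simulated run with the step of Q with Zu to Ze taken away gives an order in c_Q of 0.86.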